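The runs were computed with made-up constants; the scatter is artificial.

Starting material and target together hold the charge, bar a gap of 1.50% averaged over delta's last two readings, so a flask can be reckoned through the starting material left.

common to all: gas 1.4 mM (held)

| charge | starting material | second substrate | capture agent | free catalyst | temperature | remark | time |
|---|---|---|---|---|---|---|---|
| alpha | 0.016 M | 1 equiv | 0.32 mM | 10 mol% | 25 °C | run made earlier |  |
| beta | 0.016 M | 1 equiv | 0.32 mM | 14 mol% | 40 °C | run made earlier |  |
| gamma | 0.016 M | 1 equiv | 0.32 mM | 22 mol% | 25 °C | run made earlier |  |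
| delta | 0.016 M | 1.5 equiv | 0.32 mM | 10 mol% | 40 °C | run made earlier |  |
| south-west | 0.016 M | 1.00 equiv | 0.320 mM | 10 mol% | 40 °C | everything together at the start | 50 h |
| south-east | 0.016 M (fed, over 20 h) | 1.00 equiv | 0.320 mM | 10 mol% | 40 °C | all else is in the flask from the start; the feed brings no volume worth counting | 50 h |
| north | 0.016 M (fed, over 20 h) | 1.00 equiv | 0.320 mM | 10 mol% |  | the addition at 20 °C, then warmed to 40 °C; the feed brings no volume worth counting | 50 h |
| north-east | 0.016 M | 1.00 equiv | 0.320 mM | 10 mol% |  | everything together at the start at 20 °C, warmed to 40 °C at 20 h | 50 h |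

| run | time / h | target / % | starting material / % |
|---|---|---|---|
| alpha | 12.0 | 7.1 | 89.6 |
| alpha | 25.0 | 17.2 | 79.6 |
| alpha | 40.0 | 28.2 | 69.5 |
| alpha | 48.0 | 33.4 | 64.3 |
| alpha | 60.0 | 40.9 | 57.3 |
| beta | 5.00 | 6.8 | 89.8 |
| beta | 10.0 | 19.0 | 78.4 |
| beta | 15.0 | 29.4 | 67.7 |
| beta | 30.0 | 54.7 | 42.6 |
| beta | 60.0 | 83.1 | 15.9 |
| gamma | 10.0 | 12.5 | 82.1 |
| gamma | 20.0 | 28.0 | 66.8 |
| gamma | 30.0 | 42.0 | 55.0 |
| gamma | 60.0 | 69.4 | 28.0 |
| gamma | 120 | 93.1 | 6.9 |
| delta | 5.00 | 3.0 | 94.1 |
| delta | 10.0 | 10.8 | 86.7 |
| delta | 15.0 | 19.6 | 78.2 |
| delta | 30.0 | 40.8 | 56.7 |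
| delta | 60.0 | 70.6 | 28.9 |

(readings scatter by 0.3 percentage points)

- at the start none of the gas is in solution

* which flask leads in amount of target, in percent of the starting material charged ("all alike" within 1.5 percentage points) (south-west / south-east / north / north-east / all alike)
* how much target is there at the end, in percent of the starting material charged: south-west
* how much target is there at the end, in percent of the starting material charged: south-east
* how much target is there at the end, in percent of the starting material charged: north
* how much target is there at the end, in percent of the starting material charged: north-east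

The runs give a ladder of times. Nearest the start is a lag: beta, with the same 1 equiv of second substrate as the four flasks, has a logarithmic tail that, as read, meets full charge at 4.02 h, and this reckoning takes that lag over, as an assumption, to the lower loading and to 20 °C. Next comes the feed of 20 h, longer than the lag. Slowest is the decay of starting material: delta's tail, at the flasks' loading and temperature but with 1.5 equiv of second substrate, reads as a pseudo-first-order constant of 0.0225 /h, a lifetime of 44.5 h, longer than the feed.

Because the lifetime is longer than the feed, this reckoning treats a fed charge nearly as if it all entered at the mid-point of the feed, and the lag, shorter than the feed, hides under it, leaving a correction of 0.405 h. Alpha's tail, 0.00939 /h, extended in temperature at a constant logarithmic slope, makes one hour at 20 °C worth 0.313 of a warm hour.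

Count then the warm hours, the hours at 40 °C that an average portion of starting material has effectively spent reacting. The flasks hold 46.0 h in south-west, 39.6 h in south-east, 35.0 h in north-east and 33.0 h in north. Target is the charge less the gap less the fraction of starting material left, the exponential of minus the constant times the warm hours, which gives 62.9%, 57.4%, 52.9% and 50.9% in that order, so by this reckoning south-west leads.

The forecast, holding that “A linear system means delay only hurts”, chose south-west with 62.3%, 56.3% for south-east, 49.5% for north and 52.5% for north-east, its north standing 1.4 percentage points below this reckoning.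

South-west ends at 63.4%, south-east at 57.3%, north-east at 52.3% and north at 50.1%, which lies 0.80 points under the reckoning from 33.0 h.

starting material + free catalyst ⇌ catalyst intermediate A (K = 26.5 /M, k = 8.83 /M/min, Ea = 49.0 kJ/mol, ΔH = 1.00 kJ/mol); reagent + catalyst intermediate A → free catalyst + target (k = 8.34 /M/min, Ea = 41.0 kJ/mol); second substrate + free catalyst ⇌ catalyst intermediate B (K = 17700 /M, k = 14.5 /M/min, Ea = 40.0 kJ/mol, ΔH = −34.0 kJ/mol); reagent + catalyst intermediate B → free catalyst + second product (k = 159 /M/min, Ea = 37.0 kJ/mol); catalyst intermediate A + capture agent → trapped intermediate (k = 0.177 /M/min, Ea = 67.0 kJ/mol); gas ⇌ reagent, rate k6*(csat - [reagent]) (kL = 0.105 /min); (constants at 40 °C) North read at 30 h has 20.0 h fewer warm hours, so 13.0 h, and the same reckoning gives 23.9% target. North at that reading holds starting material at 74.2% and target at 23.4% of the charge.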